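## Analysis of the target

Pestalone B (26) is a benzophenone: two benzene rings joined through one ketone carbon, with no further ring and no stereocentre, so the problem is purely one of substitution pattern. Ring A carries the ketone at A1, hydroxyl at A2, bromine at A3, methyl at A4, hydrogen at A5 and methoxy at A6. Ring B carries the aroyl group at B1, a formyl group at B2, hydroxyls at B3 and B5 on either side of its only hydrogen (B4), and a prenyl group at B6. Both rings are 2,6-disubstituted at the carbon bound to the ketone, so the carbonyl sits between four ortho substituents; the rings are twisted, but the aryl–carbonyl axes are not stereo-elements that must be controlled. The sensitive parts are the formyl group ortho to the diaryl ketone (base converts such a 1,4-dicarbonyl array to a phthalide by hydride transfer, and amines convert it to isoindole derivatives), the prenyl alkene beside the B5 phenol (acid closes it to a dimethylchroman), the aryl bromide (no halogen–metal exchange, no hydrogenolysis) and the free phenols. The hard part is ring B: six different substituents, three of them carbon groups on the adjacent positions B6, B1 and B2, and a hindered aryl–CO–aryl link. The strategy rests on the 1,3-dioxygenation of ring B around B4–H: B1, B2, B3 and B4 correspond to C6, C5, C4 and C3 of a 4-oxygenated 2-pyrone that already carries the aroyl group and an ester, and B5–B6 correspond to the two carbons of a prenyl-substituted ynol ether. A cycloaddition with loss of CO2 then delivers ring B at the aromatic oxidation level with every substituent in place.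

## Retrosynthetic reasoning

26 ← 25 ← 23 (protecting groups). No skeletal bond is cut. The O–Si bond at B5 is cut last and the two acetal O–C bonds at B3 and A2 before it. The B5 oxygen is the only one that can add to the prenyl alkene, so it stays silylated while the acetals are removed. The silyl ether is then released under buffered, near-neutral conditions in the presence of the complete keto aldehyde. The forward steps must avoid free acid, amines and unbuffered base.

23 ← 22 ← 21 (oxidation level at B2). The formyl group is traced back through benzylic alcohol 22 to the methyl ester of 21. The ester is what the ring-forming step needs at B2 as an acceptor, so the aldehyde level is adjusted only after ring B exists. The forward reduction has to take the ester and spare the ketone, relying on the shielding of the ketone by its four ortho substituents; a mild oxidation then returns the aldehyde.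

21 ← 13 + 19 (key disconnection). The bonds B6–B1 and B5–B4 are cut. This divides ring B into a four-carbon piece B1–B4 (aroyl, ester, oxygen, hydrogen), which is the C6–C3 diene of pyrone 13, and a two-carbon piece B5–B6 (oxygen, prenyl), which is the triple bond of ynol ether 19. What is gained:
- convergence: ring A, the ketone and the ester arrive in one partner, the prenyl group and the B5 oxygen in the other;
- the aromatic oxidation level without an oxidant, because the lactone bridge of adduct 20 is expelled;
- a ring B on which nothing has to be introduced later by substitution.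

Cutting the B1–carbonyl bond instead would demand a hexasubstituted aryl nucleophile adding to a doubly ortho-substituted carbonyl. Cutting B6–prenyl or B2–formyl would leave electrophilic substitution on a crowded resorcinol. The forward reaction has to join the prenyl-bearing alkyne carbon to C6 of 13 and the silyloxy carbon to C3.

13 ← 12 ← 8 + 9 (pyrone). The pyrone is cut at the lactone bond O1–C2 and at C5–C6. This gives the symmetric five-carbon diester 9, which holds C2 to C5 with the C4 oxygen and the ester, and the aryl keto acid 8, whose acid carbon becomes C6. The diaryl ketone is therefore never made by joining two hindered aromatic carbons; it is carried in as the ketone of an α-keto acid. Forward, the enolate of 9 is C-acylated by chloride 10, the tricarbonyl compound 11 lactonizes through its enol to 12, and the acidic C4 hydroxyl is capped as an acetal to give 13.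

8 ← 7 ← 6 ← 2 + 3 (ring A side chain) and 2 ← 1. The A1–carbonyl bond is cut. A1 lies between the two oxygens of ring A, and the other position ortho to the phenol oxygen is the one that carries bromine. An acylation tethered through the phenol oxygen (aryl ester 4, cyclizing to lactone 5) can therefore reach only A1, and the two-carbon unit 3 supplies both the ketone and the acid carbon. Opening of 5 gives hydroxy ester 6, which is protected (7) and hydrolysed (8). The C–Br bond of 2 is made first on phenol 1, ortho to the free hydroxyl and para to the methoxy group, so that bromine also blocks the wrong ortho position for the tethered acylation.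

19 ← 16 ← 14 + 15 (ynol ether). The O–Si bond is cut to ynolate 18, and the C–O bond of the ynolate to acetylide 17 of terminal alkyne 16, which puts the oxygen on the alkyne terminus without ambiguity. Alkyne 16 comes from an sp–sp3 coupling of allylic bromide 14 with alkynyl Grignard reagent 15, leaving the prenyl alkene untouched.

## Alternatives that were turned down

Alternative 1: ring A made last by benzannulation on a ring B alkyne.
- Disconnection: ring A is opened at A2–A1, A6–A5, A2–A3 and A5–A4. The partners are (E)-4-bromo-1-diazo-3-methylbut-3-en-2-one (A1) and methoxyalkyne A2, in which ring B is complete, its aldehyde masked as a dioxolane and the future ketone carbon present as a silylated carbinol.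
- Forward key step: irradiation of A1 triggers a Wolff rearrangement to a bromo vinylketene. [2+2] addition to the ynol ether, 4π opening of the cyclobutenone and 6π closure of the dienylketene give phenol A3.
- For it: the positions of OH, Br, Me and OMe on ring A follow from the connectivity of the two partners. This is stronger than the chosen route, where bromine is placed by a directed electrophilic substitution (step 1). The A2 hydroxyl also emerges already distinguished from the A6 methoxy group.
- Against it: ring A is the easy ring, since commercial 1 already holds three of its substituents. Ring B, the real difficulty, would have to be assembled hexasubstituted beforehand by other means. The alkyne carbon that must react is attached to a carbinol wedged between two ortho substituents. The ketene intermediates can also add to the prenyl alkene, and the vinyl bromide of A1 is itself photolabile. After the annulation the carbinol must still be unmasked and oxidized next to a free phenol.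
- Comparison: the chosen route brings the ketone in at the right oxidation level, forms ring B and places all its substituents in one operation, and is clearly shorter.

Alternative 2: ring B as a cyclohexane-1,3-dione, aromatized late.
- Disconnection: B1–B2 and B3–B4, leading to ene-dione A4 and dimethyl malonate (A5).
- Forward key step: with methoxide base, A5 adds to the CH alkene carbon of A4, the methyl ketone enolate condenses onto one malonate ester, and dione A6 results with the B2 ester in place.
- For it: the reagents are cheap and robust, and no heat-sensitive ynol ether is needed. On cost and scalability of the ring-forming step it is stronger than the chosen route.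
- Against it: A6 is one oxidation level below the arene. The dehydrogenation must remove the hydrogens at B6 and B1, and the usual agents (halogens, quinones, noble-metal catalysts at high temperature) prefer the doubly activated B4 methylene or attack the prenyl alkene. The conjugate addition must also choose between the two ends of an ene-dione. A4 already contains the hindered aryl ketone, so that problem is only moved. The three stereocentres of A6 are irrelevant to the target but make it a mixture of diastereomers and tautomers. The resorcinol finally obtained has both oxygens free, including the one beside the prenyl group.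
- Comparison: in the chosen route aromaticity comes from loss of the lactone bridge, so no oxidant ever meets the prenyl group.

Alternative 3: ring B from a bis(silyloxy)diene and an alkynoate.
- Disconnection: B6–B1 and B3–B2. Diene A7 supplies B3 to B6 with the prenyl group on its terminus. Alkynoate A8 supplies B1 and B2, with the ester on B2 and ring A attached through a silylated carbinol.
- Forward key step: the nucleophilic terminus of A7 adds to the β-carbon of the ynoate, the ring closes at the ketene acetal carbon, and loss of the methoxy group on mild acid work-up gives resorcylate A9.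
- For it: this is a well-tried route to resorcylates, its regiochemistry is dictated by the ester, it runs at lower temperature than a pyrone cycloaddition, and both components are sturdier than 19. On reliability of the ring-forming event it is at least the equal of the chosen route.
- Against it: the alkyne carbon to be attacked bears a secondary carbinol with a 2,6-disubstituted aryl group and a bulky silyl ether, and the attacking diene terminus is itself substituted, so B6–B1 joins two hindered centres. The central carbon arrives as an alcohol and must later be desilylated and oxidized, two steps on top of the ester-to-aldehyde adjustment that both routes need. A9 has both phenols free, so the B5 hydroxyl beside the prenyl group would need protection before any acid or oxidant is used.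
- Comparison: the chosen route offers instead the ketone present from the start (it is part of the acceptor pattern of pyrone 13) and B3 and B5 oxygens that emerge differentiated, acetal against silyl ether.

Key step: step 9

Assumption: oxalyl chloride (3), dimethyl 3-oxoglutarate (9), prenyl bromide (14) and ethynylmagnesium bromide in THF (15) are taken as commercial; the only chiral compound on the route, bridged lactone 20, is a racemic transient.

## Route

Step 1
Reactants: 1 3-methoxy-5-methylphenol
Product: 2 2-bromo-5-methoxy-3-methylphenol
Conditions: NBS (1.0 equiv), i-Pr2NH (cat.), CH2Cl2, −78 → 0 °C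
Reagents that add atoms: N-bromosuccinimide, O=C1CCC(=O)N1Br
Why: Amine-catalysed ortho-bromination of a phenol: the N-bromoamine formed in situ is delivered through a hydrogen bond to the phenol oxygen, so substitution goes ortho to OH, and of the two ortho carbons the one para to the methoxy group is the more activated; one equivalent of reagent at low temperature limits dibromination.

Step 2
Reactants: 2 2-bromo-5-methoxy-3-methylphenol; 3 oxalyl chloride
Product: 6 methyl (3-bromo-2-hydroxy-6-methoxy-4-methylphenyl)(oxo)acetate, via aryl chlorooxoacetate 4 (not isolated), via benzofuran-2,3-dione 5 (not isolated)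
Conditions: (COCl)2 (excess), ClCH2CH2Cl, 60 °C, then evaporate; AlCl3, CH2Cl2, 0 °C; MeOH, 0 °C → rt
Reagents that add atoms: methanol, CO
Why: O-Acylation gives ester 4, whose acid chloride can reach only the one free ortho carbon (the other holds bromine) in an intramolecular Friedel–Crafts acylation activated by the ortho methoxy and para methyl groups; brief AlCl3 treatment at 0 °C should close lactone 5 without cleaving the methyl ether, and methanol opens the reactive aryl ester to the hydrogen-bonded hydroxy keto ester 6.

Step 3
Reactants: 6 methyl (3-bromo-2-hydroxy-6-methoxy-4-methylphenyl)(oxo)acetate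
Product: 7 methyl [3-bromo-6-methoxy-2-(methoxymethoxy)-4-methylphenyl](oxo)acetate
Conditions: MOMCl, i-Pr2NEt, CH2Cl2, 0 °C → rt
Reagents that add atoms: chloromethyl methyl ether, COCCl
Why: O-Alkylation of an acidic, carbonyl-flanked phenol with a reactive α-chloro ether and a hindered amine; the keto ester has no enolizable hydrogen and is inert.

Step 4
Reactants: 7 methyl [3-bromo-6-methoxy-2-(methoxymethoxy)-4-methylphenyl](oxo)acetate
Product: 8 [3-bromo-6-methoxy-2-(methoxymethoxy)-4-methylphenyl](oxo)acetic acid
Conditions: LiOH, THF/H2O, 0 °C; then 1 M HCl to pH 3, 0 °C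
Reagents that add atoms: lithium hydroxide (hydroxide oxygen), [Li+].[OH-]
Why: Saponification of an α-keto ester is fast at 0 °C because the neighbouring ketone activates the ester, while the aryl ketone is shielded by its two ortho substituents; brief cold acidification spares the acetal.

Step 5
Reactants: 8 [3-bromo-6-methoxy-2-(methoxymethoxy)-4-methylphenyl](oxo)acetic acid; 9 dimethyl 3-oxoglutarate
Product: 12 methyl 6-[3-bromo-6-methoxy-2-(methoxymethoxy)-4-methylbenzoyl]-4-hydroxy-2-oxo-2H-pyran-5-carboxylate, via keto acid chloride 10 (not isolated), via acylated oxoglutarate 11 (not isolated)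
Conditions: Me2C=C(Cl)NMe2, CH2Cl2, 0 °C → rt; 9, MgCl2, pyridine, CH2Cl2, 0 °C → rt; DBU, PhMe, 80 °C; aq. citric acid
Reagents that add atoms: none
Why: The chloroenamine gives chloride 10 without free HCl, so the acetal survives; the magnesium-chelated enolate of 9 is C-acylated at the acid chloride carbonyl, far more electrophilic than the shielded aryl ketone (MgCl2–amine acylation of β-keto esters), and in 11 the enol of the new ketone lactonizes onto the remote ester with loss of methanol, the usual 6-exo-trig closure of a 3,5-dioxo ester to a 4-hydroxy-2-pyrone.

Step 6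
Reactants: 12 methyl 6-[3-bromo-6-methoxy-2-(methoxymethoxy)-4-methylbenzoyl]-4-hydroxy-2-oxo-2H-pyran-5-carboxylate
Product: 13 methyl 6-[3-bromo-6-methoxy-2-(methoxymethoxy)-4-methylbenzoyl]-4-(methoxymethoxy)-2-oxo-2H-pyran-5-carboxylate
Conditions: MOMCl, i-Pr2NEt, CH2Cl2, 0 °C
Reagents that add atoms: chloromethyl methyl ether, COCCl
Why: O-Alkylation of the vinylogous acid by a hard electrophile goes to the C4 oxygen; the acetal turns the acidic hydroxyl into a neutral alkoxy group that cannot protonate the ynol ether in step 9.

Step 7
Reactants: 14 prenyl bromide (1-bromo-3-methylbut-2-ene); 15 ethynylmagnesium bromide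
Product: 16 5-methylhex-4-en-1-yne
Conditions: CuCl (cat.), THF, 0 °C → rt
Reagents that add atoms: none
Why: Copper-catalysed coupling of an alkynyl Grignard reagent with an allylic bromide; with a prenyl halide, substitution at the primary carbon (SN2) is preferred over attack at the tertiary end, giving the skipped enyne, which is used as a THF solution because it is volatile.

Step 8
Reactants: 16 5-methylhex-4-en-1-yne
Product: 19 triisopropyl[(5-methylhex-4-en-1-yn-1-yl)oxy]silane, via lithium acetylide 17 (not isolated), via lithium ynolate 18 (not isolated)
Conditions: n-BuLi, THF, −78 °C; t-BuOOLi (from t-BuOOH, LiN(SiMe3)2), −78 → 0 °C; i-Pr3SiOTf, −78 → 0 °C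
Reagents that add atoms: tert-butyl hydroperoxide (as its lithium salt), CC(C)(C)OO; triisopropylsilyl trifluoromethanesulfonate, CC(C)[Si](OS(=O)(=O)C(F)(F)F)(C(C)C)C(C)C
Why: The acetylide attacks the peroxide oxygen with loss of tert-butoxide (oxidation of a metal acetylide to an ynolate), and the bulky silyl triflate silylates the ynolate on oxygen to the isolable triisopropylsilyl ynol ether; only the terminal C–H is acidic enough for n-BuLi at −78 °C.

Step 9
Reactants: 13 methyl 6-[3-bromo-6-methoxy-2-(methoxymethoxy)-4-methylbenzoyl]-4-(methoxymethoxy)-2-oxo-2H-pyran-5-carboxylate; 19 triisopropyl[(5-methylhex-4-en-1-yn-1-yl)oxy]silane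
Product: 21 methyl 2-[3-bromo-6-methoxy-2-(methoxymethoxy)-4-methylbenzoyl]-6-(methoxymethoxy)-3-(3-methylbut-2-enyl)-4-(triisopropylsilyloxy)benzoate, via bridged bicyclic lactone 20 (not isolated)
Conditions: 19 (2 equiv), PhMe, 100 °C, sealed tube
Reagents that add atoms: none
Why: Inverse-electron-demand Diels–Alder reaction of an acceptor-substituted 2-pyrone with an electron-rich alkyne followed by cycloreversion, the reaction type known for ester- and acyl-substituted 2-pyrones with ynamines, ynol ethers and ketene acetals. The prenyl-bearing carbon of 19, its nucleophilic terminus, bonds to pyrone C6, which is β to the C5 ester, δ to the lactone carbonyl and attached to the ring oxygen; the developing silyl ketenium carbon is captured by C3, the far end of the dienolate, so both bonds form in one asynchronous [4+2] event (in the stepwise limit a 6-exo-dig closure onto the ketenium carbon). Ring B is thus closed by intermolecular cycloaddition across C3 and C6 to give the 2-oxabicyclo[2.2.2]octadienone 20, whose lactone bridge leaves as CO2 in an irreversible, aromatizing retro-[4+2]. The two bridgehead stereocentres of 20 form as a racemate, are tied to each other by the bicycle and vanish on aromatization, so no stereocontrol is needed. The selectivity needed is regiochemical (prenyl carbon next to the aroyl carbon, silyloxy carbon next to C–H) and follows from matching the polarized alkyne with the polarized diene; the C6 ketone lowers the LUMO further, while the C4 acetal oxygen raises it only moderately because it sits on the central carbon of the C3–C4–C5 unit. Chemoselectivity should hold because the ynol ether is far more nucleophilic than the prenyl alkene, the rod-shaped alkyne can reach the crowded C6 without meeting the ortho groups of ring A, and no acid or metal salt is present that could hydrolyse 19 or trigger enyne cycloisomerization. All six substituents of ring B (B1 aroyl, B2 ester, B3 acetal oxygen, B4 hydrogen, B5 silyloxy, B6 prenyl) are placed in this one step.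

Step 10
Reactants: 21 methyl 2-[3-bromo-6-methoxy-2-(methoxymethoxy)-4-methylbenzoyl]-6-(methoxymethoxy)-3-(3-methylbut-2-enyl)-4-(triisopropylsilyloxy)benzoate
Product: 22 [3-bromo-6-methoxy-2-(methoxymethoxy)-4-methylphenyl][2-(hydroxymethyl)-3-(methoxymethoxy)-6-(3-methylbut-2-enyl)-5-(triisopropylsilyloxy)phenyl]methanone
Conditions: i-Bu2AlH (2.5 equiv), CH2Cl2, −78 °C; aq. potassium sodium tartrate
Reagents that add atoms: none
Why: Hydride reduction of the aryl ester to the benzylic alcohol at −78 °C, helped by chelation of aluminium to the neighbouring acetal oxygen, while the diaryl ketone, shielded by four ortho substituents and twisted out of conjugation, should react much more slowly; silyl ether, acetals, bromide and alkene are inert.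

Step 11
Reactants: 22 [3-bromo-6-methoxy-2-(methoxymethoxy)-4-methylphenyl][2-(hydroxymethyl)-3-(methoxymethoxy)-6-(3-methylbut-2-enyl)-5-(triisopropylsilyloxy)phenyl]methanone
Product: 23 2-[3-bromo-6-methoxy-2-(methoxymethoxy)-4-methylbenzoyl]-6-(methoxymethoxy)-3-(3-methylbut-2-enyl)-4-(triisopropylsilyloxy)benzaldehyde
Conditions: Dess–Martin periodinane, pyridine, CH2Cl2, 0 °C → rt
Reagents that add atoms: none
Why: Dess–Martin oxidation of a primary benzylic alcohol stops at the aldehyde and tolerates the prenyl alkene, the electron-rich arenes, the silyl ether and the acetals; any cyclic hemiketal with the neighbouring ketone is in equilibrium with the open hydroxy ketone, which is the species oxidized.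

Step 12
Reactants: 23 2-[3-bromo-6-methoxy-2-(methoxymethoxy)-4-methylbenzoyl]-6-(methoxymethoxy)-3-(3-methylbut-2-enyl)-4-(triisopropylsilyloxy)benzaldehyde
Product: 25 2-(3-bromo-2-hydroxy-6-methoxy-4-methylbenzoyl)-6-hydroxy-3-(3-methylbut-2-enyl)-4-(triisopropylsilyloxy)benzaldehyde, via bis(trimethylsilyl) ether 24 (not isolated)
Conditions: Me3SiOTf, 2,2'-bipyridyl, MeCN, 0 °C → rt; then H2O
Reagents that add atoms: none
Why: Silyl triflate–bipyridyl cleavage of aryl methoxymethyl ethers: the buffered silyl electrophile activates each acetal, the aryl oxygen passes to silicon (24) and the methoxymethyl unit to pyridine nitrogen, and water hydrolyses both; no Brønsted acid is present, so aldehyde and prenyl group are untouched, and the bulky triisopropylsilyl ether stays on B5 and keeps that oxygen from closing onto the prenyl group.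

Step 13
Reactants: 25 2-(3-bromo-2-hydroxy-6-methoxy-4-methylbenzoyl)-6-hydroxy-3-(3-methylbut-2-enyl)-4-(triisopropylsilyloxy)benzaldehyde
Product: 26 pestalone B, 2-(3-bromo-2-hydroxy-6-methoxy-4-methylbenzoyl)-4,6-dihydroxy-3-(3-methylbut-2-enyl)benzaldehyde
Conditions: Bu4NF, AcOH (1:1), THF, 0 °C
Reagents that add atoms: none
Why: Fluoride cleaves an aryl silyl ether quickly at 0 °C (strong Si–F bond, phenoxide leaving group); one equivalent of acetic acid keeps the medium near neutral so that the ortho-formyl ketone should not undergo base-induced hydride transfer to a phthalide, and the other two phenols are held in hydrogen bonds to their carbonyl groups.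

## Compound list

1 | 3-methoxy-5-methylphenol | COc1cc(C)cc(O)c1 | starting material
2 | 2-bromo-5-methoxy-3-methylphenol | COc1cc(C)c(Br)c(O)c1 | intermediate
3 | oxalyl chloride | O=C(Cl)C(=O)Cl | starting material
4 | 2-bromo-5-methoxy-3-methylphenyl chloro(oxo)acetate (not isolated) | COc1cc(C)c(Br)c(OC(=O)C(=O)Cl)c1 | intermediate
5 | 7-bromo-4-methoxy-6-methyl-1-benzofuran-2,3-dione (not isolated) | COc1cc(C)c(Br)c2OC(=O)C(=O)c12 | intermediate
6 | methyl (3-bromo-2-hydroxy-6-methoxy-4-methylphenyl)(oxo)acetate | COC(=O)C(=O)c1c(OC)cc(C)c(Br)c1O | intermediate
7 | methyl [3-bromo-6-methoxy-2-(methoxymethoxy)-4-methylphenyl](oxo)acetate | COCOc1c(Br)c(C)cc(OC)c1C(=O)C(=O)OC | intermediate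
8 | [3-bromo-6-methoxy-2-(methoxymethoxy)-4-methylphenyl](oxo)acetic acid | COCOc1c(Br)c(C)cc(OC)c1C(=O)C(=O)O | intermediate
9 | dimethyl 3-oxoglutarate (dimethyl 3-oxopentanedioate) | COC(=O)CC(=O)CC(=O)OC | starting material
10 | [3-bromo-6-methoxy-2-(methoxymethoxy)-4-methylphenyl](oxo)acetyl chloride (not isolated) | COCOc1c(Br)c(C)cc(OC)c1C(=O)C(=O)Cl | intermediate
11 | dimethyl 2-{[3-bromo-6-methoxy-2-(methoxymethoxy)-4-methylphenyl](oxo)acetyl}-3-oxopentanedioate (not isolated) | COC(=O)CC(=O)C(C(=O)OC)C(=O)C(=O)c1c(OC)cc(C)c(Br)c1OCOC | intermediate
12 | methyl 6-[3-bromo-6-methoxy-2-(methoxymethoxy)-4-methylbenzoyl]-4-hydroxy-2-oxo-2H-pyran-5-carboxylate | COC(=O)C1=C(C(=O)c2c(OC)cc(C)c(Br)c2OCOC)OC(=O)C=C1O | intermediate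
13 | methyl 6-[3-bromo-6-methoxy-2-(methoxymethoxy)-4-methylbenzoyl]-4-(methoxymethoxy)-2-oxo-2H-pyran-5-carboxylate | COCOC1=CC(=O)OC(C(=O)c2c(OC)cc(C)c(Br)c2OCOC)=C1C(=O)OC | intermediate
14 | prenyl bromide (1-bromo-3-methylbut-2-ene) | CC(C)=CCBr | starting material
15 | ethynylmagnesium bromide | C#C[Mg]Br | starting material
16 | 5-methylhex-4-en-1-yne | CC(C)=CCC#C | intermediate
17 | lithium 5-methylhex-4-en-1-yn-1-ide (not isolated) | [Li]C#CCC=C(C)C | intermediate
18 | lithium 5-methylhex-4-en-1-yn-1-olate (not isolated) | [Li]OC#CCC=C(C)C | intermediate
19 | triisopropyl[(5-methylhex-4-en-1-yn-1-yl)oxy]silane | CC(C)=CCC#CO[Si](C(C)C)(C(C)C)C(C)C | intermediate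
20 | racemic methyl 1-[3-bromo-6-methoxy-2-(methoxymethoxy)-4-methylbenzoyl]-8-(methoxymethoxy)-6-(3-methylbut-2-enyl)-3-oxo-5-(triisopropylsilyloxy)-2-oxabicyclo[2.2.2]octa-5,7-diene-7-carboxylate (one enantiomer drawn; not isolated) | O=C1O[C@]2(C(=O)c3c(OC)cc(C)c(Br)c3OCOC)C(C(=O)OC)=C(OCOC)[C@H]1C(O[Si](C(C)C)(C(C)C)C(C)C)=C2CC=C(C)C | intermediate
21 | methyl 2-[3-bromo-6-methoxy-2-(methoxymethoxy)-4-methylbenzoyl]-6-(methoxymethoxy)-3-(3-methylbut-2-enyl)-4-(triisopropylsilyloxy)benzoate | COC(=O)c1c(OCOC)cc(O[Si](C(C)C)(C(C)C)C(C)C)c(CC=C(C)C)c1C(=O)c1c(OC)cc(C)c(Br)c1OCOC | intermediate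
22 | [3-bromo-6-methoxy-2-(methoxymethoxy)-4-methylphenyl][2-(hydroxymethyl)-3-(methoxymethoxy)-6-(3-methylbut-2-enyl)-5-(triisopropylsilyloxy)phenyl]methanone | OCc1c(OCOC)cc(O[Si](C(C)C)(C(C)C)C(C)C)c(CC=C(C)C)c1C(=O)c1c(OC)cc(C)c(Br)c1OCOC | intermediate
23 | 2-[3-bromo-6-methoxy-2-(methoxymethoxy)-4-methylbenzoyl]-6-(methoxymethoxy)-3-(3-methylbut-2-enyl)-4-(triisopropylsilyloxy)benzaldehyde | O=Cc1c(OCOC)cc(O[Si](C(C)C)(C(C)C)C(C)C)c(CC=C(C)C)c1C(=O)c1c(OC)cc(C)c(Br)c1OCOC | intermediate
24 | 2-[3-bromo-6-methoxy-4-methyl-2-(trimethylsilyloxy)benzoyl]-3-(3-methylbut-2-enyl)-4-(triisopropylsilyloxy)-6-(trimethylsilyloxy)benzaldehyde (not isolated) | O=Cc1c(O[Si](C)(C)C)cc(O[Si](C(C)C)(C(C)C)C(C)C)c(CC=C(C)C)c1C(=O)c1c(OC)cc(C)c(Br)c1O[Si](C)(C)C | intermediate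
25 | 2-(3-bromo-2-hydroxy-6-methoxy-4-methylbenzoyl)-6-hydroxy-3-(3-methylbut-2-enyl)-4-(triisopropylsilyloxy)benzaldehyde | O=Cc1c(O)cc(O[Si](C(C)C)(C(C)C)C(C)C)c(CC=C(C)C)c1C(=O)c1c(OC)cc(C)c(Br)c1O | intermediate
26 | pestalone B, 2-(3-bromo-2-hydroxy-6-methoxy-4-methylbenzoyl)-4,6-dihydroxy-3-(3-methylbut-2-enyl)benzaldehyde | COc1cc(C)c(Br)c(O)c1C(=O)c1c(C=O)c(O)cc(O)c1CC=C(C)C | target

## Step count and least certain steps

Total: 13 steps. Longest linear sequence: 11 steps (steps 1–6 and 9–13, from 1). The alkyne arm is 2 steps (7 and 8).

Step 9 (key step). The pyrone is deactivated by its C4 oxygen and crowded at C6, so cycloaddition may be slower than thermal isomerization or self-condensation of the ynol ether, which would consume the alkyne without ring formation. Fallback, setting out from 13 and returning at 21: replace the alkyne by a ketene acetal, a stronger π-nucleophile and an established partner of acceptor-substituted 2-pyrones. Commercial methyl 5-methylhex-4-enoate F1 is converted with LiN(i-Pr)2 and then i-Pr3SiOTf into the O-silyl ketene acetal [(1-methoxy-5-methylhexa-1,4-dien-1-yl)oxy]triisopropylsilane F2. Heating 13 with F2 should give, after cycloaddition with the same orientation and loss of CO2, the cyclohexadiene F3. Pyridinium p-toluenesulfonate then removes methanol from F3 (protonation at the more basic methoxy oxygen, aromatization as driving force) to give 21.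

Step 5. The α-keto acid chloride may lose CO to give the aroyl chloride, the enolate may be acylated on oxygen, or the tricarbonyl intermediate may close in a direction other than the pyrone. Fallback, from 8 to 12: assemble the pyrone from the other side. Activation of 8 with carbonyldiimidazole and reaction with Mg(O2CCH2CO2Me)2 gives, after decarboxylation, methyl 4-[3-bromo-6-methoxy-2-(methoxymethoxy)-4-methylphenyl]-3,4-dioxobutanoate F4. Condensation of F4 with malonyl dichloride (C-acylation of the active methylene, O-acylation of the enol of the adjacent ketone) gives 4-hydroxypyrone 12 directly. Any loss of the aryl acetal to the HCl released would be made good in step 6 by using excess MOMCl.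

Step 10. Hydride may also add to the diaryl ketone, giving mixtures of reduction levels. Fallback, from 21 to 23: accept full reduction. LiAlH4 in THF at 0 °C should reduce ester and ketone to the racemic diol [3-bromo-6-methoxy-2-(methoxymethoxy)-4-methylphenyl][2-(hydroxymethyl)-3-(methoxymethoxy)-6-(3-methylbut-2-enyl)-5-(triisopropylsilyloxy)phenyl]methanol F5. A double Swern oxidation then returns keto aldehyde 23; both alcohols are activated before the amine base is added, which avoids lactol formation and over-oxidation to a phthalide.

Step 1. Bromination may occur para to the hydroxyl (between methoxy and methyl) or twice. Fallback, from 1 to 2: mute the hydroxyl so that the methoxy group alone directs. Acetylation (Ac2O, pyridine) gives 3-methoxy-5-methylphenyl acetate F6; NBS in MeCN should brominate para to the methoxy group to give 2-bromo-5-methoxy-3-methylphenyl acetate F7; K2CO3 in MeOH releases 2.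

Step 13. Even buffered fluoride generates phenoxide next to the formyl ketone and may start the base-induced hydride transfer to a phthalide. Fallback, from 22 to 26: remove the silyl group before the aldehyde exists and make the non-basic acetal cleavage the last step. Bu4NF on 22 gives [3-bromo-6-methoxy-2-(methoxymethoxy)-4-methylphenyl][3-hydroxy-6-(hydroxymethyl)-5-(methoxymethoxy)-2-(3-methylbut-2-enyl)phenyl]methanone F8. MnO2 in CH2Cl2 oxidizes the benzylic alcohol to 2-[3-bromo-6-methoxy-2-(methoxymethoxy)-4-methylbenzoyl]-4-hydroxy-6-(methoxymethoxy)-3-(3-methylbut-2-enyl)benzaldehyde F9. The silyl triflate–bipyridyl conditions of step 12 then cleave both acetals of F9 to give 26.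

## Further compounds

F1 | step 9 | methyl 5-methylhex-4-enoate | COC(=O)CCC=C(C)C
F2 | step 9 | [(1-methoxy-5-methylhexa-1,4-dien-1-yl)oxy]triisopropylsilane (mixture of alkene isomers at the ketene acetal) | COC(O[Si](C(C)C)(C(C)C)C(C)C)=CCC=C(C)C
F3 | step 9 | methyl 2-[3-bromo-6-methoxy-2-(methoxymethoxy)-4-methylbenzoyl]-4-methoxy-6-(methoxymethoxy)-3-(3-methylbut-2-enyl)-4-(triisopropylsilyloxy)cyclohexa-1,5-diene-1-carboxylate (racemic, mixture of diastereomers) | COC(=O)C1=C(C(=O)c2c(OC)cc(C)c(Br)c2OCOC)C(CC=C(C)C)C(OC)(O[Si](C(C)C)(C(C)C)C(C)C)C=C1OCOC
F4 | step 5 | methyl 4-[3-bromo-6-methoxy-2-(methoxymethoxy)-4-methylphenyl]-3,4-dioxobutanoate | COC(=O)CC(=O)C(=O)c1c(OC)cc(C)c(Br)c1OCOC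
F5 | step 10 | racemic [3-bromo-6-methoxy-2-(methoxymethoxy)-4-methylphenyl][2-(hydroxymethyl)-3-(methoxymethoxy)-6-(3-methylbut-2-enyl)-5-(triisopropylsilyloxy)phenyl]methanol (one enantiomer drawn) | OCc1c(OCOC)cc(O[Si](C(C)C)(C(C)C)C(C)C)c(CC=C(C)C)c1[C@H](O)c1c(OC)cc(C)c(Br)c1OCOC
F6 | step 1 | 3-methoxy-5-methylphenyl acetate | CC(=O)Oc1cc(C)cc(OC)c1
F7 | step 1 | 2-bromo-5-methoxy-3-methylphenyl acetate | CC(=O)Oc1cc(OC)cc(C)c1Br
F8 | step 13 | [3-bromo-6-methoxy-2-(methoxymethoxy)-4-methylphenyl][3-hydroxy-6-(hydroxymethyl)-5-(methoxymethoxy)-2-(3-methylbut-2-enyl)phenyl]methanone | OCc1c(OCOC)cc(O)c(CC=C(C)C)c1C(=O)c1c(OC)cc(C)c(Br)c1OCOC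
F9 | step 13 | 2-[3-bromo-6-methoxy-2-(methoxymethoxy)-4-methylbenzoyl]-4-hydroxy-6-(methoxymethoxy)-3-(3-methylbut-2-enyl)benzaldehyde | O=Cc1c(OCOC)cc(O)c(CC=C(C)C)c1C(=O)c1c(OC)cc(C)c(Br)c1OCOC
A1 | alternative 1 | (E)-4-bromo-1-diazo-3-methylbut-3-en-2-one | [N-]=[N+]=CC(=O)/C(C)=C/Br
A2 | alternative 1 | racemic 2-{2-[1-(tert-butyldimethylsilyloxy)-3-methoxyprop-2-yn-1-yl]-4,6-bis(methoxymethoxy)-3-(3-methylbut-2-enyl)phenyl}-1,3-dioxolane (one enantiomer drawn) | COC#C[C@@H](O[Si](C)(C)C(C)(C)C)c1c(C2OCCO2)c(OCOC)cc(OCOC)c1CC=C(C)C
A3 | alternative 1 | racemic 2-bromo-6-{(tert-butyldimethylsilyloxy)[2-(1,3-dioxolan-2-yl)-3,5-bis(methoxymethoxy)-6-(3-methylbut-2-enyl)phenyl]methyl}-5-methoxy-3-methylphenol (one enantiomer drawn) | COc1cc(C)c(Br)c(O)c1[C@@H](O[Si](C)(C)C(C)(C)C)c1c(C2OCCO2)c(OCOC)cc(OCOC)c1CC=C(C)C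
A4 | alternative 2 | (E)-1-[3-bromo-6-methoxy-2-(methoxymethoxy)-4-methylphenyl]-3-(3-methylbut-2-enyl)pent-2-ene-1,4-dione | CC(=O)/C(CC=C(C)C)=C/C(=O)c1c(OC)cc(C)c(Br)c1OCOC
A5 | alternative 2 | dimethyl malonate | COC(=O)CC(=O)OC
A6 | alternative 2 | racemic methyl trans,trans-6-[3-bromo-6-methoxy-2-(methoxymethoxy)-4-methylbenzoyl]-5-(3-methylbut-2-enyl)-2,4-dioxocyclohexane-1-carboxylate (one enantiomer drawn) | O=C1CC(=O)[C@@H](CC=C(C)C)[C@H](C(=O)c2c(OC)cc(C)c(Br)c2OCOC)[C@H]1C(=O)OC
A7 | alternative 3 | (3Z)-1-methoxy-7-methyl-1,3-bis(trimethylsilyloxy)octa-1,3,6-triene | COC(O[Si](C)(C)C)=C/C(O[Si](C)(C)C)=C/CC=C(C)C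
A8 | alternative 3 | racemic methyl 4-[3-bromo-6-methoxy-2-(methoxymethoxy)-4-methylphenyl]-4-(tert-butyldimethylsilyloxy)but-2-ynoate (one enantiomer drawn) | COC(=O)C#C[C@H](O[Si](C)(C)C(C)(C)C)c1c(OC)cc(C)c(Br)c1OCOC
A9 | alternative 3 | racemic methyl 2-{[3-bromo-6-methoxy-2-(methoxymethoxy)-4-methylphenyl](tert-butyldimethylsilyloxy)methyl}-4,6-dihydroxy-3-(3-methylbut-2-enyl)benzoate (one enantiomer drawn) | COC(=O)c1c(O)cc(O)c(CC=C(C)C)c1[C@H](O[Si](C)(C)C(C)(C)C)c1c(OC)cc(C)c(Br)c1OCOC
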